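**Retrosynthetic overview**
1. Target 14 ⇐ pentabenzyl ether 13; hydrogenolysis comes last so the single methyl ether is never at risk.
2. Ring C of the apigenin half ⇐ o-iodophenol 9 + CO + alkyne 10 (carbonylative annulation, which also brings in ring B of that half).
3. Key disconnection: the hindered 8–6'' biaryl bond is not made by aryl–aryl cross-coupling of two flavones. Ring A of the apigenin half enters as quinone 5, attacked at its C1 carbonyl by the C8-magnesiated acacetin ether; reductive aromatisation of the p-quinol leaves the phenol para to the new bond, which fixes the 6''-linkage.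
4. Building blocks: commercial acacetin 1 (rings A, C and B of the 8-linked half preformed) and quinone 5 from 3,5-bis(benzyloxy)phenol 4.
5. Order of ring formation: acacetin rings (bought) → ring A of the apigenin half (aromatised from the quinone, step 4) → ring C of the apigenin half (step 6).

Assumption: the target SMILES carries no stereodescriptor and the molecule has no stereocentre, so the hindered 8–6'' biaryl axis is taken as unspecified and is formed as the racemate.

**Route**

Step 1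
Reactants: 1 acacetin (5,7-dihydroxy-2-(4-methoxyphenyl)-4H-chromen-4-one)
Product: 2 5,7-bis(benzyloxy)-2-(4-methoxyphenyl)-4H-chromen-4-one
Conditions: BnBr (3 equiv), K2CO3 (4 equiv), DMF, 80 °C
Reagents that add atoms: benzyl bromide, BrCc1ccccc1
Why: Williamson ether synthesis in which the 7-OH alkylates readily and the hydrogen-bonded 5-OH follows at 80 °C, giving a substrate without a free 5-OH so that halogenation is later steered to C8; no stereocentre is involved.

Step 2
Reactants: 2 5,7-bis(benzyloxy)-2-(4-methoxyphenyl)-4H-chromen-4-one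
Product: 3 5,7-bis(benzyloxy)-8-iodo-2-(4-methoxyphenyl)-4H-chromen-4-one
Conditions: NIS (1.1 equiv), TFA (0.3 equiv), MeCN/CH2Cl2, rt
Reagents that add atoms: N-iodosuccinimide, O=C1CCC(=O)N1I
Why: Electrophilic aromatic iodination, which in 5,7-dialkoxyflavones without a free 5-OH goes to C8 (para to the 5-alkoxy group and less hindered than C6, which is shielded by the 5-O-benzyl group turned away from the peri carbonyl), while ring B and the benzyl rings are far less activated; no stereocentre is involved.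

Step 3
Reactants: 4 3,5-bis(benzyloxy)phenol
Product: 5 2,6-bis(benzyloxy)cyclohexa-2,5-diene-1,4-dione (2,6-bis(benzyloxy)-1,4-benzoquinone)
Conditions: (KSO3)2NO (2.5 equiv), KH2PO4 buffer, acetone/H2O, rt
Reagents that add atoms: potassium nitrosodisulfonate (Fremy's salt), [K+].[K+].[O]N(S(=O)(=O)[O-])S(=O)(=O)[O-]
Why: Teuber oxidation in which one Fremy radical abstracts the phenolic hydrogen and a second attacks the free para position to give the p-quinone with both benzyl ethers untouched; no stereocentre is involved.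

Step 4
Reactants: 3 5,7-bis(benzyloxy)-8-iodo-2-(4-methoxyphenyl)-4H-chromen-4-one, 5 2,6-bis(benzyloxy)-1,4-benzoquinone
Product: 8 5,7-bis(benzyloxy)-8-[2,6-bis(benzyloxy)-4-hydroxyphenyl]-2-(4-methoxyphenyl)-4H-chromen-4-one, via 8-chloromagnesio flavone 6 (not isolated), via p-quinol adduct 7 (not isolated)
Conditions: iPrMgCl·LiCl (1.1 equiv), THF, −40 °C; then 5 (1.3 equiv), LaCl3·2LiCl (1 equiv), −78 → −20 °C; then AcOH, Zn dust, 0 °C → rt
Reagents that add atoms: none
Why: Proposed new method: iodine–magnesium exchange at C8 should be fast at −40 °C because the two flanking oxygens stabilise the aryl anion while the γ-pyrone carbonyl is a poor electrophile, the aryl then adds 1,2 to the quinone carbonyl lying between the two benzyloxy-bearing carbons (the other carbonyl is a doubly vinylogous ester and deactivated, and the flanking ether oxygens chelate the metal), and Zn/AcOH reductively aromatises the p-quinol with loss of the tertiary hydroxyl so that the phenol ends up para to the new biaryl bond; the closest known reaction type is aryl-metal 1,2-addition to quinones or quinone monoketals followed by reductive aromatisation of the p-quinol to a 4-arylphenol, and no stereocentre arises because the new ring is symmetric about the biaryl bond.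

Step 5
Reactants: 8 5,7-bis(benzyloxy)-8-[2,6-bis(benzyloxy)-4-hydroxyphenyl]-2-(4-methoxyphenyl)-4H-chromen-4-one
Product: 9 5,7-bis(benzyloxy)-8-[2,6-bis(benzyloxy)-4-hydroxy-3-iodophenyl]-2-(4-methoxyphenyl)-4H-chromen-4-one
Conditions: NIS (1.0 equiv), CH2Cl2, −40 → 0 °C
Reagents that add atoms: N-iodosuccinimide, O=C1CCC(=O)N1I
Why: Electrophilic ortho-iodination of a phenol, in which the two equivalent positions ortho to the free OH on the phloroglucinol-type ring are by far the most nucleophilic sites so that one equivalent of NIS at low temperature gives the mono-iodide; the biaryl axis becomes stereogenic here and is formed racemic.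

Step 6
Reactants: 9 5,7-bis(benzyloxy)-8-[2,6-bis(benzyloxy)-4-hydroxy-3-iodophenyl]-2-(4-methoxyphenyl)-4H-chromen-4-one, 10 1-(benzyloxy)-4-ethynylbenzene
Product: 13 5,7-bis(benzyloxy)-8-[5,7-bis(benzyloxy)-2-(4-(benzyloxy)phenyl)-4-oxo-4H-chromen-6-yl]-2-(4-methoxyphenyl)-4H-chromen-4-one, via ynone 11 (not isolated), via enaminone 12 (not isolated)
Conditions: 10 (1.5 equiv), CO (1 atm), PdCl2(PPh3)2 (5 mol %), dppp (5 mol %), thiourea (5 mol %), Et2NH, 50 °C
Reagents that add atoms: carbon monoxide, [C-]#[O+]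
Why: Pd-catalysed carbonylative Sonogashira coupling followed by amine-mediated cycloisomerisation, in which the aroyl-palladium species from 9 and CO is alkynylated by 10 and the ynone passes in Et2NH through the enaminone and closes by 6-endo addition–elimination of the ortho phenol to the flavone instead of the aurone, the phenol para to the axis becoming O1'' so that the linkage is C6''; no new stereocentre is formed.

Step 7
Reactants: 13 5,7-bis(benzyloxy)-8-[5,7-bis(benzyloxy)-2-(4-(benzyloxy)phenyl)-4-oxo-4H-chromen-6-yl]-2-(4-methoxyphenyl)-4H-chromen-4-one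
Product: 14 5,7-dihydroxy-8-[5,7-dihydroxy-2-(4-hydroxyphenyl)-4-oxo-4H-chromen-6-yl]-2-(4-methoxyphenyl)-4H-chromen-4-one
Conditions: H2 (1 atm), 10% Pd/C, THF/MeOH 1:1, rt
Reagents that add atoms: none
Why: Catalytic hydrogenolysis of the five benzyl aryl ethers, under which the aryl methyl ether and the chromone C2=C3 bonds are inert and the racemic axis is untouched.

**Compound list**

1 | acacetin, 5,7-dihydroxy-2-(4-methoxyphenyl)-4H-chromen-4-one | COc1ccc(cc1)-c1cc(=O)c2c(O)cc(O)cc2o1 | starting material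
2 | 5,7-bis(benzyloxy)-2-(4-methoxyphenyl)-4H-chromen-4-one | COc1ccc(cc1)-c1cc(=O)c2c(OCc3ccccc3)cc(OCc3ccccc3)cc2o1 | intermediate
3 | 5,7-bis(benzyloxy)-8-iodo-2-(4-methoxyphenyl)-4H-chromen-4-one | COc1ccc(cc1)-c1cc(=O)c2c(OCc3ccccc3)cc(OCc3ccccc3)c(I)c2o1 | intermediate
4 | 3,5-bis(benzyloxy)phenol | Oc1cc(OCc2ccccc2)cc(OCc2ccccc2)c1 | starting material
5 | 2,6-bis(benzyloxy)cyclohexa-2,5-diene-1,4-dione (C1 carbonyl lies between the two benzyloxy-bearing carbons) | O=C1C=C(OCc2ccccc2)C(=O)C(OCc2ccccc2)=C1 | intermediate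
6 | [5,7-bis(benzyloxy)-2-(4-methoxyphenyl)-4-oxo-4H-chromen-8-yl]magnesium chloride, LiCl complex (forms in the flask in step 4) | COc1ccc(cc1)-c1cc(=O)c2c(OCc3ccccc3)cc(OCc3ccccc3)c([Mg]Cl)c2o1 | intermediate
7 | p-quinol, 5,7-bis(benzyloxy)-8-[2,6-bis(benzyloxy)-1-hydroxy-4-oxocyclohexa-2,5-dien-1-yl]-2-(4-methoxyphenyl)-4H-chromen-4-one (forms in the flask in step 4 as its magnesium alkoxide, protonated by AcOH) | COc1ccc(cc1)-c1cc(=O)c2c(OCc3ccccc3)cc(OCc3ccccc3)c(c2o1)C1(O)C(OCc2ccccc2)=CC(=O)C=C1OCc1ccccc1 | intermediate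
8 | 5,7-bis(benzyloxy)-8-[2,6-bis(benzyloxy)-4-hydroxyphenyl]-2-(4-methoxyphenyl)-4H-chromen-4-one (no stereogenic axis yet) | COc1ccc(cc1)-c1cc(=O)c2c(OCc3ccccc3)cc(OCc3ccccc3)c(c2o1)-c1c(OCc2ccccc2)cc(O)cc1OCc1ccccc1 | intermediate
9 | 5,7-bis(benzyloxy)-8-[2,6-bis(benzyloxy)-4-hydroxy-3-iodophenyl]-2-(4-methoxyphenyl)-4H-chromen-4-one (racemic about the biaryl axis) | COc1ccc(cc1)-c1cc(=O)c2c(OCc3ccccc3)cc(OCc3ccccc3)c(c2o1)-c1c(OCc2ccccc2)c(I)c(O)cc1OCc1ccccc1 | intermediate
10 | 1-(benzyloxy)-4-ethynylbenzene | C#Cc1ccc(OCc2ccccc2)cc1 | starting material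
11 | ynone, 5,7-bis(benzyloxy)-8-{2,6-bis(benzyloxy)-3-[3-(4-(benzyloxy)phenyl)prop-2-ynoyl]-4-hydroxyphenyl}-2-(4-methoxyphenyl)-4H-chromen-4-one (racemic axis; forms in the flask in step 6) | COc1ccc(cc1)-c1cc(=O)c2c(OCc3ccccc3)cc(OCc3ccccc3)c(c2o1)-c1c(OCc2ccccc2)c(C(=O)C#Cc2ccc(OCc3ccccc3)cc2)c(O)cc1OCc1ccccc1 | intermediate
12 | enaminone, 5,7-bis(benzyloxy)-8-{2,6-bis(benzyloxy)-3-[3-(4-(benzyloxy)phenyl)-3-(diethylamino)prop-2-enoyl]-4-hydroxyphenyl}-2-(4-methoxyphenyl)-4H-chromen-4-one (racemic axis; alkene geometry not defined; forms in the flask in step 6) | COc1ccc(cc1)-c1cc(=O)c2c(OCc3ccccc3)cc(OCc3ccccc3)c(c2o1)-c1c(OCc2ccccc2)c(C(=O)C=C(N(CC)CC)c2ccc(OCc3ccccc3)cc2)c(O)cc1OCc1ccccc1 | intermediate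
13 | 5,7-bis(benzyloxy)-8-[5,7-bis(benzyloxy)-2-(4-(benzyloxy)phenyl)-4-oxo-4H-chromen-6-yl]-2-(4-methoxyphenyl)-4H-chromen-4-one (racemic about the 8–6'' axis) | COc1ccc(cc1)-c1cc(=O)c2c(OCc3ccccc3)cc(OCc3ccccc3)c(c2o1)-c1c(OCc2ccccc2)cc2oc(cc(=O)c2c1OCc1ccccc1)-c1ccc(OCc2ccccc2)cc1 | intermediate
14 | 5,7-dihydroxy-8-[5,7-dihydroxy-2-(4-hydroxyphenyl)-4-oxo-4H-chromen-6-yl]-2-(4-methoxyphenyl)-4H-chromen-4-one (axis unspecified in the target; obtained racemic) | COc1ccc(-c2cc(=O)c3c(O)cc(O)c(-c4c(O)cc5oc(-c6ccc(O)cc6)cc(=O)c5c4O)c3o2)cc1 | target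

**Summary and fallbacks**

Total step count: 7 (including the one-step side branch 4 → 5).
Longest linear sequence: 6 steps (1 → 2 → 3 → 8 → 9 → 13 → 14).

The three steps most likely to fail:

Step 4 is the riskiest: the exchange reagent may attack the pyranone, electron transfer to the quinone may outrun addition, or the aryl may add at the wrong carbonyl. The fallback sets out from 3 (and uses 4) and comes back at 8 by conventional cross-coupling. Miyaura borylation of 3 (B2pin2, PdCl2(dppf), KOAc, dioxane, 90 °C) gives 5,7-bis(benzyloxy)-2-(4-methoxyphenyl)-8-(4,4,5,5-tetramethyl-1,3,2-dioxaborolan-2-yl)-4H-chromen-4-one F1. Bromination of 4 para to the hydroxyl (Bu4NBr3, CH2Cl2/MeOH, 0 °C, separated from the ortho isomer) gives 4-bromo-3,5-bis(benzyloxy)phenol F2. Suzuki–Miyaura coupling of F1 with F2 (Pd(OAc)2, SPhos, K3PO4, toluene/H2O, 100 °C) then delivers 8.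

Step 6 is second: on this hindered iodide, aminocarbonylation by Et2NH or direct non-carbonylative coupling may compete. The fallback sets out from 8 and comes back at 13 by the classical chalcone route. C-acetylation ortho to the phenol (Ac2O, BF3·OEt2, rt; any O-acetate is cleaved in the next basic step) gives 8-[3-acetyl-2,6-bis(benzyloxy)-4-hydroxyphenyl]-5,7-bis(benzyloxy)-2-(4-methoxyphenyl)-4H-chromen-4-one F3. Claisen–Schmidt condensation with 4-(benzyloxy)benzaldehyde (KOH, EtOH/THF, rt) gives the (E)-chalcone F4. Oxidative cyclisation (I2 cat., DMSO, 120 °C) gives 13.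

Step 5 is third: di-iodination of the doubly activated phenol ring may compete. The fallback sets out from 8 and comes back at ynone 11, avoiding the halide altogether. Magnesium-mediated ortho-formylation (MgCl2, Et3N, paraformaldehyde, MeCN, reflux), which stops cleanly at mono-substitution, gives 5,7-bis(benzyloxy)-8-[2,6-bis(benzyloxy)-3-formyl-4-hydroxyphenyl]-2-(4-methoxyphenyl)-4H-chromen-4-one F5. Addition of the bromomagnesium acetylide of 10 (from 10 and EtMgBr, THF, 0 °C, 2.2 equiv) gives the propargylic alcohol F6. MnO2 in CH2Cl2 oxidises F6 to 11, which closes to 13 on stirring in Et2NH as in step 6.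

**Further compounds**

F1 | step 4 | 5,7-bis(benzyloxy)-2-(4-methoxyphenyl)-8-(4,4,5,5-tetramethyl-1,3,2-dioxaborolan-2-yl)-4H-chromen-4-one | COc1ccc(cc1)-c1cc(=O)c2c(OCc3ccccc3)cc(OCc3ccccc3)c(B3OC(C)(C)C(C)(C)O3)c2o1
F2 | step 4 | 4-bromo-3,5-bis(benzyloxy)phenol | Oc1cc(OCc2ccccc2)c(Br)c(OCc2ccccc2)c1
F3 | step 6 | 8-[3-acetyl-2,6-bis(benzyloxy)-4-hydroxyphenyl]-5,7-bis(benzyloxy)-2-(4-methoxyphenyl)-4H-chromen-4-one (racemic axis) | COc1ccc(cc1)-c1cc(=O)c2c(OCc3ccccc3)cc(OCc3ccccc3)c(c2o1)-c1c(OCc2ccccc2)c(C(C)=O)c(O)cc1OCc1ccccc1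
F4 | step 6 | 5,7-bis(benzyloxy)-8-{2,6-bis(benzyloxy)-3-[(E)-3-(4-(benzyloxy)phenyl)prop-2-enoyl]-4-hydroxyphenyl}-2-(4-methoxyphenyl)-4H-chromen-4-one (racemic axis) | COc1ccc(cc1)-c1cc(=O)c2c(OCc3ccccc3)cc(OCc3ccccc3)c(c2o1)-c1c(OCc2ccccc2)c(C(=O)/C=C/c2ccc(OCc3ccccc3)cc2)c(O)cc1OCc1ccccc1
F5 | step 5 | 5,7-bis(benzyloxy)-8-[2,6-bis(benzyloxy)-3-formyl-4-hydroxyphenyl]-2-(4-methoxyphenyl)-4H-chromen-4-one (racemic axis) | COc1ccc(cc1)-c1cc(=O)c2c(OCc3ccccc3)cc(OCc3ccccc3)c(c2o1)-c1c(OCc2ccccc2)c(C=O)c(O)cc1OCc1ccccc1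
F6 | step 5 | 5,7-bis(benzyloxy)-8-{2,6-bis(benzyloxy)-3-[3-(4-(benzyloxy)phenyl)-1-hydroxyprop-2-yn-1-yl]-4-hydroxyphenyl}-2-(4-methoxyphenyl)-4H-chromen-4-one (mixture of stereoisomers at the carbinol and the axis) | COc1ccc(cc1)-c1cc(=O)c2c(OCc3ccccc3)cc(OCc3ccccc3)c(c2o1)-c1c(OCc2ccccc2)c(C(O)C#Cc2ccc(OCc3ccccc3)cc2)c(O)cc1OCc1ccccc1
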